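**Retrosynthetic overview**
1. Target 19 ⇐ global hydrogenolysis of 18 ⇐ trans-selective Friedel–Crafts union of ring B of the upper isoflavan 10 with the C4 cation of the lower cis-isoflavan-4-ol 17 (sets lower C4).
2. Upper isoflavan 9/10 ⇐ pyran ring closed by C–O bond formation in the key step: enantioconvergent reductive cycloetherification of phenol–enol ether 7 (sets upper C3).
3. 7 ⇐ deoxybenzoin 5 (Wittig one-carbon homologation, desilylation) ⇐ ketone α-arylation of O-benzylpaeonol 2 with silylated bromoresorcinol 4.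
4. 17 ⇐ transfer hydrogenation with dynamic kinetic resolution of isoflavanone 16 (sets lower C3) ⇐ α-arylation of chromanone 15 with aryl bromide 13.
5. Ring order: the lower pyran ring comes with commercial 14, the upper pyran ring is formed in step 5, and the halves are joined in step 12.

Assumption: 1, 3, 11 and 14 are taken as cheap catalogue chemicals, and the catalyst enantiomer quoted in step 11 is the one expected to give the drawn configuration (the mirror-image catalyst is used if a model run shows the opposite sense); in step 5 whichever catalyst enantiomer delivers (3R)-9 in a model run is used.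
Ring labels: ring A = benzo ring of the upper chroman; ring B = central 2-oxy-4-methoxyphenyl ring; ring C = benzo ring of the lower chroman; ring D = 3-oxy-2,4-dimethoxyphenyl ring.

**Step 1**
Reactants: 1 1-(2-hydroxy-4-methoxyphenyl)ethan-1-one (paeonol)
Product: 2 1-[2-(benzyloxy)-4-methoxyphenyl]ethan-1-one
Conditions: BnBr, K2CO3, DMF, 60 °C
Reagents that add atoms: benzyl bromide, BrCc1ccccc1
Why: Williamson ether synthesis, in which warm carbonate/DMF overcomes the hydrogen-bonded ortho-hydroxy ketone; no stereocentre is involved.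

**Step 2**
Reactants: 3 4-bromobenzene-1,3-diol
Product: 4 [(4-bromo-1,3-phenylene)bis(oxy)]bis(triisopropylsilane)
Conditions: iPr3SiCl (2.2 equiv), imidazole, DMF, 25 °C
Reagents that add atoms: triisopropylsilyl chloride, CC(C)[Si](Cl)(C(C)C)C(C)C
Why: Imidazole-promoted O-silylation of both phenols, giving silyl ethers that tolerate the mild-base arylation and the ylide and are later removed by fluoride without touching an enol ether.

**Step 3**
Reactants: 2 1-[2-(benzyloxy)-4-methoxyphenyl]ethan-1-one; 4 [(4-bromo-1,3-phenylene)bis(oxy)]bis(triisopropylsilane)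
Product: 5 1-[2-(benzyloxy)-4-methoxyphenyl]-2-{2,4-bis[(triisopropylsilyl)oxy]phenyl}ethan-1-one
Conditions: Pd(OAc)2 (3 mol %), XPhos (6 mol %), K3PO4, toluene, 100 °C
Reagents that add atoms: none
Why: Palladium-catalysed α-arylation of an aryl methyl ketone (enolate arylation), mono-selective because the ortho-silyloxy aryl group makes the product enolate too hindered for a second arylation.

**Step 4**
Reactants: 5 1-[2-(benzyloxy)-4-methoxyphenyl]-2-{2,4-bis[(triisopropylsilyl)oxy]phenyl}ethan-1-one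
Product: 7 4-{2-[2-(benzyloxy)-4-methoxyphenyl]-3-methoxyprop-2-en-1-yl}benzene-1,3-diol (E/Z mixture), via bis-TIPS enol ether 6 (not isolated)
Conditions: Ph3P(CH2OMe)Cl, KN(SiMe3)2, THF, −78 to 25 °C; then Bu4NF, 0 °C
Reagents that add atoms: (methoxymethyl)triphenylphosphonium chloride, COC[P+](c1ccccc1)(c1ccccc1)c1ccccc1.[Cl-]
Why: Wittig methoxymethylenation adds the C2 carbon at the aldehyde oxidation level, and fluoride desilylation in the same flask frees the ring A phenols under basic conditions that leave the enol ether intact.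

**Step 5 (key step)**
Reactants: 7 4-{2-[2-(benzyloxy)-4-methoxyphenyl]-3-methoxyprop-2-en-1-yl}benzene-1,3-diol
Product: 9 (3R)-3-[2-(benzyloxy)-4-methoxyphenyl]chroman-7-ol, via 2-methoxychroman acetal 8 (not isolated)
Conditions: 3,3'-bis(2,4,6-triisopropylphenyl)-BINOL N-triflylphosphoramide (10 mol %, the enantiomer that gives the drawn configuration), 5 Å MS, toluene, 25 °C, 1 h; then Hantzsch ester (1.5 equiv), 40 °C
Reagents that add atoms: none
Why: Proposed new method: enantioconvergent reductive cycloetherification, in which the chiral acid protonates the enol ether at C3, the ortho-phenol of ring A captures the oxocarbenium at C2 (new C–O bond and pyran ring, acetal 8), loss of methanol gives a cyclic aryl oxocarbenium that epimerises at C3 through the 3-aryl-4H-chromene, and the chiral counter-anion lets the Hantzsch ester deliver hydride to C2 of only one ion-pair diastereomer (dynamic kinetic resolution), giving the 3R isoflavan; the closest known reaction type is the chiral phosphoric acid/Hantzsch ester reductive amination of α-branched aldehydes with dynamic kinetic resolution, here moved from C–N to C–O bond formation.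

**Step 6**
Reactants: 9 (3R)-3-[2-(benzyloxy)-4-methoxyphenyl]chroman-7-ol
Product: 10 benzyl (3R)-3-[2-(benzyloxy)-4-methoxyphenyl]chroman-7-yl carbonate
Conditions: CbzCl, pyridine, CH2Cl2, 0 °C
Reagents that add atoms: benzyl chloroformate, O=C(Cl)OCc1ccccc1
Why: O-acylation of the only free phenol with a chloroformate, which makes ring A electron-poor for the later Friedel–Crafts step and is removed in the final hydrogenolysis.

**Step 7**
Reactants: 11 2,6-dimethoxyphenol
Product: 12 2-(benzyloxy)-1,3-dimethoxybenzene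
Conditions: BnBr, K2CO3, DMF, 25 °C
Reagents that add atoms: benzyl bromide, BrCc1ccccc1
Why: Williamson ether synthesis protecting the future ring D phenol.

**Step 8**
Reactants: 12 2-(benzyloxy)-1,3-dimethoxybenzene
Product: 13 2-(benzyloxy)-4-bromo-1,3-dimethoxybenzene
Conditions: NBS (1.0 equiv), MeCN, 0 to 25 °C
Reagents that add atoms: N-bromosuccinimide, O=C1CCC(=O)N1Br
Why: Electrophilic aromatic bromination at the position ortho to one methoxy and para to the other, as for 1,2,3-trialkoxybenzenes, because the flanked central ether is twisted out of conjugation.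

**Step 9**
Reactants: 14 7-hydroxychroman-4-one
Product: 15 7-(benzyloxy)chroman-4-one
Conditions: BnBr, K2CO3, acetone, reflux
Reagents that add atoms: benzyl bromide, BrCc1ccccc1
Why: Williamson ether synthesis under mild base that does not open the chromanone ring.

**Step 10**
Reactants: 15 7-(benzyloxy)chroman-4-one; 13 2-(benzyloxy)-4-bromo-1,3-dimethoxybenzene
Product: 16 rac-7-(benzyloxy)-3-[3-(benzyloxy)-2,4-dimethoxyphenyl]chroman-4-one
Conditions: Pd(OAc)2 (5 mol %), tBu3P·HBF4 (10 mol %), NaOtBu, toluene, 60 °C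
Reagents that add atoms: none
Why: Palladium-catalysed α-arylation of a chroman-4-one enolate, kept to mono-arylation by the ortho-methoxy aryl bromide; C3 is formed racemic and is corrected in step 11.

**Step 11**
Reactants: 16 rac-7-(benzyloxy)-3-[3-(benzyloxy)-2,4-dimethoxyphenyl]chroman-4-one
Product: 17 (3R,4R)-7-(benzyloxy)-3-[3-(benzyloxy)-2,4-dimethoxyphenyl]chroman-4-ol (cis)
Conditions: RuCl(p-cymene)[(R,R)-TsDPEN] (2 mol %), HCO2H/Et3N (5:2), EtOAc, 40 °C
Reagents that add atoms: none
Why: Noyori–Ikariya asymmetric transfer hydrogenation with dynamic kinetic resolution, in which Et3N epimerises the α-aryl ketone through its enol and the catalyst reduces only the 3R ketone from the face anti to the aryl group, giving the cis-(3R,4R) alcohol.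

**Step 12**
Reactants: 17 (3R,4R)-7-(benzyloxy)-3-[3-(benzyloxy)-2,4-dimethoxyphenyl]chroman-4-ol; 10 benzyl (3R)-3-[2-(benzyloxy)-4-methoxyphenyl]chroman-7-yl carbonate
Product: 18 benzyl (3R)-3-{2-(benzyloxy)-5-[(3R,4S)-7-(benzyloxy)-3-[3-(benzyloxy)-2,4-dimethoxyphenyl]chroman-4-yl]-4-methoxyphenyl}chroman-7-yl carbonate
Conditions: 10 (3 equiv, excess recovered), Bi(OTf)3 (10 mol %), CH2Cl2, −40 to −20 °C, slow addition of 17
Reagents that add atoms: none
Why: Friedel–Crafts alkylation through the C4 benzylic cation (stabilised by the ring oxygen and the 7-benzyloxy group), in which ring B attacks through its free position para to OBn and ortho to OMe on the face opposite the C3 aryl group, setting 4S (3,4-trans), while the carbonate keeps ring A unreactive.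

**Step 13**
Reactants: 18 benzyl (3R)-3-{2-(benzyloxy)-5-[(3R,4S)-7-(benzyloxy)-3-[3-(benzyloxy)-2,4-dimethoxyphenyl]chroman-4-yl]-4-methoxyphenyl}chroman-7-yl carbonate
Product: 19 (3R)-3-{2-hydroxy-5-[(3R,4S)-7-hydroxy-3-(3-hydroxy-2,4-dimethoxyphenyl)chroman-4-yl]-4-methoxyphenyl}chroman-7-ol (CNP0202416.1)
Conditions: H2 (1 atm), Pd/C, EtOAc/MeOH, 25 °C
Reagents that add atoms: none
Why: Catalytic hydrogenolysis cleaves the three benzyl ethers and the benzyl carbonate (with decarboxylation) without affecting methyl ethers, chroman rings or any stereocentre.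

**Compound list**
1 | 1-(2-hydroxy-4-methoxyphenyl)ethan-1-one (paeonol) | CC(=O)c1ccc(OC)cc1O | starting material
2 | 1-[2-(benzyloxy)-4-methoxyphenyl]ethan-1-one | CC(=O)c1ccc(OC)cc1OCc1ccccc1 | intermediate
3 | 4-bromobenzene-1,3-diol | Oc1ccc(Br)c(O)c1 | starting material
4 | [(4-bromo-1,3-phenylene)bis(oxy)]bis(triisopropylsilane) | CC(C)[Si](Oc1ccc(Br)c(O[Si](C(C)C)(C(C)C)C(C)C)c1)(C(C)C)C(C)C | intermediate
5 | 1-[2-(benzyloxy)-4-methoxyphenyl]-2-{2,4-bis[(triisopropylsilyl)oxy]phenyl}ethan-1-one | COc1ccc(C(=O)Cc2ccc(O[Si](C(C)C)(C(C)C)C(C)C)cc2O[Si](C(C)C)(C(C)C)C(C)C)c(OCc2ccccc2)c1 | intermediate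
6 | [(4-{2-[2-(benzyloxy)-4-methoxyphenyl]-3-methoxyprop-2-en-1-yl}-1,3-phenylene)bis(oxy)]bis(triisopropylsilane) (E/Z mixture, not isolated) | COC=C(Cc1ccc(O[Si](C(C)C)(C(C)C)C(C)C)cc1O[Si](C(C)C)(C(C)C)C(C)C)c1ccc(OC)cc1OCc1ccccc1 | intermediate
7 | 4-{2-[2-(benzyloxy)-4-methoxyphenyl]-3-methoxyprop-2-en-1-yl}benzene-1,3-diol (E/Z mixture) | COC=C(Cc1ccc(O)cc1O)c1ccc(OC)cc1OCc1ccccc1 | intermediate
8 | 3-[2-(benzyloxy)-4-methoxyphenyl]-2-methoxychroman-7-ol (diastereomer mixture, not isolated) | COC1Oc2cc(O)ccc2CC1c1ccc(OC)cc1OCc1ccccc1 | intermediate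
9 | (3R)-3-[2-(benzyloxy)-4-methoxyphenyl]chroman-7-ol | COc1ccc([C@@H]2COc3cc(O)ccc3C2)c(OCc2ccccc2)c1 | intermediate
10 | benzyl (3R)-3-[2-(benzyloxy)-4-methoxyphenyl]chroman-7-yl carbonate | COc1ccc([C@@H]2COc3cc(OC(=O)OCc4ccccc4)ccc3C2)c(OCc2ccccc2)c1 | intermediate
11 | 2,6-dimethoxyphenol | COc1cccc(OC)c1O | starting material
12 | 2-(benzyloxy)-1,3-dimethoxybenzene | COc1cccc(OC)c1OCc1ccccc1 | intermediate
13 | 2-(benzyloxy)-4-bromo-1,3-dimethoxybenzene | COc1ccc(Br)c(OC)c1OCc1ccccc1 | intermediate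
14 | 7-hydroxychroman-4-one | O=C1CCOc2cc(O)ccc12 | starting material
15 | 7-(benzyloxy)chroman-4-one | O=C1CCOc2cc(OCc3ccccc3)ccc12 | intermediate
16 | rac-7-(benzyloxy)-3-[3-(benzyloxy)-2,4-dimethoxyphenyl]chroman-4-one | COc1ccc(C2COc3cc(OCc4ccccc4)ccc3C2=O)c(OC)c1OCc1ccccc1 | intermediate
17 | (3R,4R)-7-(benzyloxy)-3-[3-(benzyloxy)-2,4-dimethoxyphenyl]chroman-4-ol | O[C@H]1c2ccc(OCc3ccccc3)cc2OC[C@H]1c1ccc(OC)c(OCc2ccccc2)c1OC | intermediate
18 | benzyl (3R)-3-{2-(benzyloxy)-5-[(3R,4S)-7-(benzyloxy)-3-[3-(benzyloxy)-2,4-dimethoxyphenyl]chroman-4-yl]-4-methoxyphenyl}chroman-7-yl carbonate | COc1cc(OCc2ccccc2)c([C@@H]2COc3cc(OC(=O)OCc4ccccc4)ccc3C2)cc1[C@@H]1c2ccc(OCc3ccccc3)cc2OC[C@H]1c1ccc(OC)c(OCc2ccccc2)c1OC | intermediate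
19 | (3R)-3-{2-hydroxy-5-[(3R,4S)-7-hydroxy-3-(3-hydroxy-2,4-dimethoxyphenyl)chroman-4-yl]-4-methoxyphenyl}chroman-7-ol | COc1cc(O)c([C@@H]2COc3cc(O)ccc3C2)cc1[C@@H]1c2ccc(O)cc2OC[C@H]1c1ccc(OC)c(O)c1OC | target

**Step count**
Total: 13 steps. Longest linear sequence: 7 steps (1, 3, 4, 5, 6, 12, 13).

**Three steps most likely to fail, with fallbacks**

Step 4 (Wittig reaction on a hindered, easily enolised deoxybenzoin). The fallback sets out from 5. Corey–Chaykovsky methylenation (Me3S+ I−, KOtBu, DMSO/THF) gives the 2,2-disubstituted oxirane F1. A Meinwald rearrangement (BF3·OEt2 cat., CH2Cl2, −78 °C; hydride shift to the tertiary benzylic cation) gives the α-aryl aldehyde F2. Bu4NF then gives the lactol F3, which is put through the step 5 conditions (water is lost in place of methanol) and comes back to the route at 9.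

Step 5 (the proposed new reaction; risks are premature hydride transfer to the acyclic oxocarbenium and low enantioselectivity). The fallback uses known chemistry and sets out from 5. Wittig methylenation (Ph3PCH3Br, KOtBu, THF) gives the 1,1-disubstituted alkene F4. Cobalt-catalysed asymmetric anti-Markovnikov hydroboration (CoCl2, chiral iminopyridine–oxazoline ligand, NaBHEt3, HBpin) gives the pinacol boronate F5, which is oxidised (NaBO3, THF/H2O) to the primary alcohol F6. Bu4NF gives the triol F7, and a Mitsunobu cycloetherification (PPh3, DIAD, THF, high dilution) forms the same ring C–O bond and comes back to the route at 9.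

Step 12 (cationic union; risks are elimination to the isoflav-3-ene with loss of C3 integrity, and self-alkylation of 17). The fallback sets out from 10 and 17. NBS (MeCN, 0 °C) brominates the free position of ring B para to OBn to give the aryl bromide F8. Alcohol 17 is converted in the flask into the mesylate F9 (Ms2O, iPr2NEt, DMA, 0 °C). The two are joined by a nickel/cobalt cross-electrophile coupling (NiBr2(dme), 4,4'-di-tert-butyl-2,2'-bipyridine, Co(Pc), Zn, DMA, 25 °C) through the C4 radical, which is captured anti to the C3 aryl group, and the route is rejoined at 18.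

**Further compounds**
F1 | step 4 | 2-[2-(benzyloxy)-4-methoxyphenyl]-2-{2,4-bis[(triisopropylsilyl)oxy]benzyl}oxirane (racemic) | COc1ccc(C2(Cc3ccc(O[Si](C(C)C)(C(C)C)C(C)C)cc3O[Si](C(C)C)(C(C)C)C(C)C)CO2)c(OCc2ccccc2)c1
F2 | step 4 | 2-[2-(benzyloxy)-4-methoxyphenyl]-3-{2,4-bis[(triisopropylsilyl)oxy]phenyl}propanal (racemic) | COc1ccc(C(C=O)Cc2ccc(O[Si](C(C)C)(C(C)C)C(C)C)cc2O[Si](C(C)C)(C(C)C)C(C)C)c(OCc2ccccc2)c1
F3 | step 4 | 3-[2-(benzyloxy)-4-methoxyphenyl]chroman-2,7-diol (lactol, diastereomer mixture) | COc1ccc(C2Cc3ccc(O)cc3OC2O)c(OCc2ccccc2)c1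
F4 | step 5 | [(4-{2-[2-(benzyloxy)-4-methoxyphenyl]prop-2-en-1-yl}-1,3-phenylene)bis(oxy)]bis(triisopropylsilane) | COc1ccc(C(=C)Cc2ccc(O[Si](C(C)C)(C(C)C)C(C)C)cc2O[Si](C(C)C)(C(C)C)C(C)C)c(OCc2ccccc2)c1
F5 | step 5 | 2-{(2R)-2-[2-(benzyloxy)-4-methoxyphenyl]-3-{2,4-bis[(triisopropylsilyl)oxy]phenyl}propyl}-4,4,5,5-tetramethyl-1,3,2-dioxaborolane | COc1ccc([C@H](CB2OC(C)(C)C(C)(C)O2)Cc2ccc(O[Si](C(C)C)(C(C)C)C(C)C)cc2O[Si](C(C)C)(C(C)C)C(C)C)c(OCc2ccccc2)c1
F6 | step 5 | (2R)-2-[2-(benzyloxy)-4-methoxyphenyl]-3-{2,4-bis[(triisopropylsilyl)oxy]phenyl}propan-1-ol | COc1ccc([C@H](CO)Cc2ccc(O[Si](C(C)C)(C(C)C)C(C)C)cc2O[Si](C(C)C)(C(C)C)C(C)C)c(OCc2ccccc2)c1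
F7 | step 5 | 4-{(2R)-2-[2-(benzyloxy)-4-methoxyphenyl]-3-hydroxypropyl}benzene-1,3-diol | COc1ccc([C@H](CO)Cc2ccc(O)cc2O)c(OCc2ccccc2)c1
F8 | step 12 | benzyl (3R)-3-[2-(benzyloxy)-5-bromo-4-methoxyphenyl]chroman-7-yl carbonate | COc1cc(OCc2ccccc2)c([C@@H]2COc3cc(OC(=O)OCc4ccccc4)ccc3C2)cc1Br
F9 | step 12 | (3R,4R)-7-(benzyloxy)-3-[3-(benzyloxy)-2,4-dimethoxyphenyl]chroman-4-yl methanesulfonate | CS(=O)(=O)O[C@H]1c2ccc(OCc3ccccc3)cc2OC[C@H]1c1ccc(OC)c(OCc2ccccc2)c1OC
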